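## The problem

The target is a cis-fused furo[3,4-c]furan-1-one. A tetrahydrofuran (O5, C4, C3a, C6a, C6) and a γ-lactone (C1, O2, C3, C3a, C6a) share the C3a–C6a bond. C6 carries a guaiacyl ring and C3 a syringyl ring, so the two halves differ in ring type and in aryl group, and no dimerisation shortcut exists. Four contiguous stereocentres (3S,3aR,6S,6aS) are required, with both aryl groups on the convex face. C6 and C3 are benzylic C–O centres next to para-oxygenated rings; they ionise easily and settle in the exo arrangement once the bicycle exists. C6a and C3a are C–H centres that nothing later can correct, and they carry the absolute configuration. The same benzylic C–O bonds make the molecule fragile: acid opens them reversibly, base expels them through quinone methides once the phenols are free, and hydrogenolysis cleaves them. The lactone adds sensitivity to nucleophiles, so protecting groups must leave under mild, non-reductive, near-neutral conditions. The enabling feature is the C6a–C3a bond: C6a bears the carboxyl carbon C1 and the carbinol carbon C6, C3a bears the oxymethyl carbon C4 and C3. If C3 is read as the inner carbon of a vinyl group, C1–C6a–C3a–C3=C is a γ,δ-unsaturated acid and O–C6–C6a–C1 a β-hydroxy acid, the pattern left by an ester enolate Claisen rearrangement of a β-hydroxy ester dianion.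

## Retrosynthesis

**Phenol unmasking.** Target 17 is traced to its guaiacyl triisopropylsilyl ether 16. A silyl ether is preferred to a benzyl ether because hydrogenolysis would endanger the C3–O2 and C6–O5 bonds. The forward step must remove silicon without generating a free phenoxide for any length of time.

**C3–aryl bond.** Cutting the bond between C3 and the syringyl ring of 16 gives lactol-lactone 14 and 2,6-dimethoxyphenol 15. The neighbouring cuts (C3–O2 by lactonisation after adding an aryl metal to an aldehyde, or C3–C3a by an aldol reaction) need a protected aryl nucleophile and leave C3 to substrate control in an open chain. The Friedel–Crafts cut uses the unprotected phenol and lets the bicycle direct the arene to the convex face. The forward reaction must be para-selective on 15 and must stop after one arylation.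

**C3 oxidation level.** The lactol carbon C3 of 14 is taken back to the vinyl group of tetrahydrofuran acid 12; formyl acid 13 closes spontaneously onto the cis carboxyl group. This removes one ring and one oxygenated carbon. The forward step must cleave a terminal alkene beside an electron-rich arene.

**C6–O5 bond.** Opening the ether ring of 12 at the benzylic C6–O5 bond gives the acyclic hydroxy acid 11, with O5 carried as a silyl ether. This cut is chosen over C4–O5 because closure through the C6 cation makes the configuration at C6 in 11 irrelevant. That in turn frees C6 to serve as a temporary control element. The forward step must favour ether formation over lactonisation of the carboxyl group with the C4 oxygen.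

**C6a–C3a bond (key cut).** The [3,3] retron in 11 leads to allylic β-hydroxy ester 9, reacting through its chelated dianion 10. The cut removes two stereocentres and one C–C bond and leaves a single carbinol stereocentre. It is preferred to an aldol cut at C6–C6a, which would still leave C3a to be made separately. The forward step must relay the C6 configuration to C6a and, through a chair, to C3a.

**Carbinol.** Hydroxy ester 9 comes from β-keto ester 8 by enantioselective reduction of the aryl ketone. Transfer hydrogenation is chosen because it leaves the (Z)-alkene of the allylic ester alone; reduction with dihydrogen followed by transesterification would not be as safe.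

**β-Keto ester.** Compound 8 is cut at the aryl-C(=O)–CH2 bond and at the ester C–O bond into acid 3, Meldrum's acid 6 and allylic alcohol 5. Acylation of 6 and alcoholysis of acyl Meldrum's acid 7 installs the allylic ester directly and avoids alkoxide bases that would strip the aryl silyl ether.

**Building blocks.** Acid 3 is the silyl ether of vanillic acid 1, formed through bis-silylated intermediate 2. Alcohol 5 is the mono-silyl ether of (Z)-but-2-ene-1,4-diol 4.

## Roads not taken

**Alternative 1:** The bonds O5–C4, C4–C3a and C3–O2 are cut together. Forward, the syn-aldol acid A1 condenses with formaldehyde A2 to an oxocarbenium ion at O5. This adds to the styrenyl carbon C3a, and the syringyl-stabilised cation at C3 is captured by the carboxyl group to give the dibenzyl ether A3 of the target.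
- Merits: both rings and two stereocentres arise in one step from a precursor that is one aldol reaction away from simple aryl building blocks. In step count this road is clearly shorter than the chosen one.
- Weak points: C6a in A1 is α to a carboxyl group and allylic to a styrene, so it is prone to epimerisation and to conjugation. Making A1 needs an α-selective, syn-selective and enantioselective aldol reaction of a dienolate. Under the acid of the Prins step the electron-rich benzylic C6–OH can ionise before it condenses, which would erase the only controlling centre. Carboxylate capture only works if C1 and C3 end up cis on the new ring, which the cyclisation does not guarantee. Debenzylation of A3 by hydrogenolysis threatens both benzylic C–O bonds.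
- Comparison: the chosen plan is longer. Against that it sets a stereochemical provenance in which C6a and C3a come from one catalytic reduction and one chair transition state, no configurationally fragile intermediate, and silyl groups that leave without reduction.

**Alternative 2:** The bonds C6–O5 and C6a–C3a are cut. Forward, zerovalent palladium opens 2-vinyloxirane A4 to an alkoxide-bearing π-allyl complex. The alkoxide adds to the benzylidene malonate A5 at C6 and the malonate carbon closes on the inner allyl carbon to give the 2-aryl-4-vinyltetrahydrofuran diester A6.
- Merits: the ether ring and the same C6a–C3a bond as in the chosen plan form catalytically in one step from two simple partners, and a chiral ligand could in principle set the absolute configuration. The vinyl group is ready for the same oxidative cleavage. This road reaches the stage of compound 12 in fewer steps.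
- Weak points: C6a arrives as a quaternary diester, so one ester carbon must later be removed and C6a is then set by protonation. The relationship between the C6 aryl and C3a vinyl groups depends on a reversible oxa-Michael addition followed by allylation and is not secured by a defined transition state. The benzyl esters and ether cannot be removed by hydrogenolysis without touching the vinyl group and the benzylic ether.
- Comparison: the chosen plan spends more steps before the ring exists. It offers in return both C–H stereocentres from one stereodefined event, no carbon that must be excised, and a protecting-group scheme matched to the fragile product.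

**Alternative 3:** The bonds C6–C6a and O5–C4 are cut. Forward, the palladium–trimethylenemethane zwitterion from the silyl acetate donor A8 adds through its ester-bearing carbon to O-benzylvanillin A7. The alkoxide then closes on the π-allyl terminus to give the 4-methylenetetrahydrofuran ester A9.
- Merits: the ether ring comes directly from an aldehyde, C6 and C6a are set together, and ligand control of absolute configuration is conceivable. In ring construction this is more direct than the chosen plan.
- Weak points: neither the C3a stereocentre nor the C3 carbon exists in A9. The exocyclic methylene must be hydroborated or hydroformylated with facial control, oxidised and arylated, so the steps saved early are spent later. The β,γ-unsaturated ester in A9 can slip into conjugation, which destroys C6a. Carbonyl acceptors are less reliable partners in this cycloaddition than electron-poor alkenes.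
- Comparison: the chosen plan closes no ring in its key step, but it places C1, C6a, C3a, C4 and both vinyl carbons in the correct stereochemical relationship at once.

Key step: step 5

Remark: lactol 14 is carried as a mixture of C3 epimers, because C3 is re-formed through a planar cation in step 8. The (R,R)-catalyst in step 4 is assumed to give the (R)-carbinol by the aryl ketone model.

## Route

Step 1
Reactants: 1 vanillic acid (4-hydroxy-3-methoxybenzoic acid)
Product: 3 3-methoxy-4-(triisopropylsilyloxy)benzoic acid, via triisopropylsilyl 3-methoxy-4-(triisopropylsilyloxy)benzoate 2 (not isolated)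
Conditions: iPr3SiCl (2.2 equiv), imidazole, DMF, rt; then K2CO3, MeOH–THF–H2O, rt; citric acid work-up
Reagents that add atoms: triisopropylsilyl chloride, CC(C)[Si](Cl)(C(C)C)C(C)C
Why: Silylation of both acidic OH groups with silyl chloride and imidazole, then selective solvolysis of the much more labile silyl ester; the hindered aryl silyl ether should resist carbonate and later survive amide base, Lewis acid and ozone.

Step 2
Reactants: 4 (Z)-but-2-ene-1,4-diol
Product: 5 (Z)-4-(tert-butyldimethylsilyloxy)but-2-en-1-ol
Conditions: NaH (1.0 equiv), THF, 0 °C → rt; then t-BuMe2SiCl (1.0 equiv)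
Reagents that add atoms: tert-butyldimethylsilyl chloride, CC(C)(C)[Si](C)(C)Cl
Why: Monosilylation of a symmetric diol through its sparingly soluble monosodium alkoxide, which biases the reaction toward the mono-ether; the (Z)-geometry is not touched.

Step 3
Reactants: 3 3-methoxy-4-(triisopropylsilyloxy)benzoic acid, 6 Meldrum's acid (2,2-dimethyl-1,3-dioxane-4,6-dione), 5 (Z)-4-(tert-butyldimethylsilyloxy)but-2-en-1-ol
Product: 8 (Z)-4-(tert-butyldimethylsilyloxy)but-2-enyl 3-[3-methoxy-4-(triisopropylsilyloxy)phenyl]-3-oxopropanoate, via acyl Meldrum's acid 7 (not isolated)
Conditions: DCC, DMAP, CH2Cl2, 0 °C → rt; filter, aq. KHSO4 wash; then 5, toluene, 90 °C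
Reagents that add atoms: none
Why: Carbodiimide-mediated C-acylation of Meldrum's acid, then thermal cycloreversion to an acylketene that is trapped by alcohol 5 (β-keto ester synthesis by Meldrum's acid acylation–alcoholysis); no alkoxide base is present, so both silyl ethers and the (Z)-alkene should persist.

Step 4
Reactants: 8 (Z)-4-(tert-butyldimethylsilyloxy)but-2-enyl 3-[3-methoxy-4-(triisopropylsilyloxy)phenyl]-3-oxopropanoate
Product: 9 (Z)-4-(tert-butyldimethylsilyloxy)but-2-enyl (3R)-3-hydroxy-3-[3-methoxy-4-(triisopropylsilyloxy)phenyl]propanoate
Conditions: RuCl[(R,R)-TsDPEN](p-cymene) (1 mol %), HCO2H–Et3N (5:2), CH2Cl2, 30 °C (TsDPEN = N-tosyl-1,2-diphenylethylenediamine)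
Reagents that add atoms: none
Why: Noyori asymmetric transfer hydrogenation of an aryl ketone; the Ru–H/N–H pair delivers hydride and proton to the carbonyl face selected by the CH/π contact between the aryl ring and the cymene ligand, and the (R,R)-ligand is expected to give the (R)-carbinol at C6; the isolated alkene, the ester and the silyl ethers are not reduced.

Step 5
Reactants: 9 (Z)-4-(tert-butyldimethylsilyloxy)but-2-enyl (3R)-3-hydroxy-3-[3-methoxy-4-(triisopropylsilyloxy)phenyl]propanoate
Product: 11 (2S,3R)-3-(tert-butyldimethylsilyloxymethyl)-2-{(R)-hydroxy[3-methoxy-4-(triisopropylsilyloxy)phenyl]methyl}pent-4-enoic acid, via chelated dilithium alkoxide enolate 10 (not isolated)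
Conditions: LiN(iPr)2 (2.3 equiv), THF, −78 °C; then −78 → 50 °C; aq. HCl to pH 3, 0 °C
Reagents that add atoms: none
Why: Two equivalents of amide base remove the hydroxyl proton and one α-proton to give dianion 10, in which lithium bridges the alkoxide and enolate oxygens in a six-membered chelate, so that C6 is cis to the enolate O–Li and the allyloxy group is trans to it. On warming, the allyl ester enolate undergoes the [3,3]-sigmatropic shift (dianionic Ireland–Claisen rearrangement of a β-hydroxy allyl ester, the sigmatropic counterpart of the Fráter–Seebach alkylation), which forms the C6a–C3a bond, breaks the ester C–O bond and leaves a carboxylate and a terminal vinyl group; no ring is closed. C6a is controlled by the C6 carbinol: the allyl arm folds over the face of the chelate opposite to the aryl group, giving the anti (6R,6aS) relationship. C3a is controlled by the chair transition state, in which the chelate-fixed enolate places C6 equatorial and the (Z)-alkene places the silyloxymethyl group axial, so that C1 and the vinyl group emerge in the relationship that later becomes the cis ring fusion. The step needs enolate-geometry, π-facial and chair-over-boat selectivity, secured respectively by chelation, by the aryl group on the chelate ring and by the chair preference of acyclic allyl esters. The dianion should resist retro-aldol cleavage and β-elimination, since either would expel a doubly charged fragment. C6 is carried in the configuration opposite to the target on purpose, because it is re-formed in step 6.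

Step 6
Reactants: 11 (2S,3R)-3-(tert-butyldimethylsilyloxymethyl)-2-{(R)-hydroxy[3-methoxy-4-(triisopropylsilyloxy)phenyl]methyl}pent-4-enoic acid
Product: 12 (2S,3S,4R)-2-[3-methoxy-4-(triisopropylsilyloxy)phenyl]-4-vinyltetrahydrofuran-3-carboxylic acid
Conditions: BF3·OEt2 (0.3 equiv), CH2Cl2, −40 → 0 °C
Reagents that add atoms: none
Why: Lewis-acid ionisation of the electron-rich benzylic carbinol gives a para-silyloxy-stabilised cation that is captured 5-exo by the oxygen of the silyl ether (desilylative cycloetherification), so no free γ-hydroxy acid that could lactonise is formed; closure is reversible and places the aryl group trans to the C6a carboxyl group, which sets C6 as (S) whatever its earlier configuration.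

Step 7
Reactants: 12 (2S,3S,4R)-2-[3-methoxy-4-(triisopropylsilyloxy)phenyl]-4-vinyltetrahydrofuran-3-carboxylic acid
Product: 14 (3aR,6S,6aS)-3-hydroxy-6-[3-methoxy-4-(triisopropylsilyloxy)phenyl]tetrahydro-1H,3H-furo[3,4-c]furan-1-one (C3 epimers), via formyl acid 13 (not isolated)
Conditions: O3, CH2Cl2, −78 °C (Sudan Red 7B end point); then Me2S, −78 °C → rt
Reagents that add atoms: ozone, [O-][O+]=O
Why: Ozonolysis with reductive work-up should cleave the terminal alkene much faster than ozone attacks the silylated arene, the indicator marking the end point; aldehyde 13 is cis to the carboxyl group and closes spontaneously to the pseudo-acid (lactol-lactone), which also protects C3a from epimerisation.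

Step 8
Reactants: 14 (3aR,6S,6aS)-3-hydroxy-6-[3-methoxy-4-(triisopropylsilyloxy)phenyl]tetrahydro-1H,3H-furo[3,4-c]furan-1-one, 15 2,6-dimethoxyphenol
Product: 16 (3S,3aR,6S,6aS)-3-(4-hydroxy-3,5-dimethoxyphenyl)-6-[3-methoxy-4-(triisopropylsilyloxy)phenyl]tetrahydro-1H,3H-furo[3,4-c]furan-1-one
Conditions: BF3·OEt2 (1.5 equiv), 15 (1.2 equiv), CH2Cl2, −40 → 0 °C
Reagents that add atoms: none
Why: Friedel–Crafts arylation of a cyclic acyloxycarbenium ion generated from the pseudo-acid lactol, as in the arylation of hydroxyphthalides and hydroxybutenolides; the phenol reacts para to OH because both ortho positions are blocked, and attack on the convex face of the cis-fused bicycle gives the exo (3S) aryl group, which is also the thermodynamic isomer.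

Step 9
Reactants: 16 (3S,3aR,6S,6aS)-3-(4-hydroxy-3,5-dimethoxyphenyl)-6-[3-methoxy-4-(triisopropylsilyloxy)phenyl]tetrahydro-1H,3H-furo[3,4-c]furan-1-one
Product: 17 (3S,3aR,6S,6aS)-3-(4-hydroxy-3,5-dimethoxyphenyl)-6-(4-hydroxy-3-methoxyphenyl)tetrahydro-1H,3H-furo[3,4-c]furan-1-one
Conditions: Bu4NF (1.2 equiv), AcOH (1.5 equiv), THF, 0 °C
Reagents that add atoms: none
Why: Fluoride cleavage of the aryl silyl ether; acetic acid buffering keeps the medium non-basic, so that the phenoxides cannot expel the benzylic C3–O2 or C6–O5 oxygen through a quinone methide and no centre should epimerise.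

## Compound list

1 | vanillic acid (4-hydroxy-3-methoxybenzoic acid) | COc1cc(C(=O)O)ccc1O | starting material
2 | triisopropylsilyl 3-methoxy-4-(triisopropylsilyloxy)benzoate | COc1cc(C(=O)O[Si](C(C)C)(C(C)C)C(C)C)ccc1O[Si](C(C)C)(C(C)C)C(C)C | intermediate (not isolated)
3 | 3-methoxy-4-(triisopropylsilyloxy)benzoic acid | COc1cc(C(=O)O)ccc1O[Si](C(C)C)(C(C)C)C(C)C | intermediate
4 | (Z)-but-2-ene-1,4-diol | OC/C=C\CO | starting material
5 | (Z)-4-(tert-butyldimethylsilyloxy)but-2-en-1-ol | OC/C=C\CO[Si](C)(C)C(C)(C)C | intermediate
6 | Meldrum's acid (2,2-dimethyl-1,3-dioxane-4,6-dione) | CC1(C)OC(=O)CC(=O)O1 | starting material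
7 | 5-{hydroxy[3-methoxy-4-(triisopropylsilyloxy)phenyl]methylene}-2,2-dimethyl-1,3-dioxane-4,6-dione (acyl Meldrum's acid) | COc1cc(C(O)=C2C(=O)OC(C)(C)OC2=O)ccc1O[Si](C(C)C)(C(C)C)C(C)C | intermediate (not isolated)
8 | (Z)-4-(tert-butyldimethylsilyloxy)but-2-enyl 3-[3-methoxy-4-(triisopropylsilyloxy)phenyl]-3-oxopropanoate | COc1cc(C(=O)CC(=O)OC/C=C\CO[Si](C)(C)C(C)(C)C)ccc1O[Si](C(C)C)(C(C)C)C(C)C | intermediate
9 | (Z)-4-(tert-butyldimethylsilyloxy)but-2-enyl (3R)-3-hydroxy-3-[3-methoxy-4-(triisopropylsilyloxy)phenyl]propanoate | COc1cc([C@H](O)CC(=O)OC/C=C\CO[Si](C)(C)C(C)(C)C)ccc1O[Si](C(C)C)(C(C)C)C(C)C | intermediate (precursor of the key step)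
10 | dilithium alkoxide enolate of 9 (C6 cis to the enolate O–Li, six-membered lithium chelate) | COc1cc([C@H]([O-])/C=C(\[O-])OC/C=C\CO[Si](C)(C)C(C)(C)C)ccc1O[Si](C(C)C)(C(C)C)C(C)C.[Li+].[Li+] | intermediate (not isolated)
11 | (2S,3R)-3-(tert-butyldimethylsilyloxymethyl)-2-{(R)-hydroxy[3-methoxy-4-(triisopropylsilyloxy)phenyl]methyl}pent-4-enoic acid | COc1cc([C@H](O)[C@@H](C(=O)O)[C@H](CO[Si](C)(C)C(C)(C)C)C=C)ccc1O[Si](C(C)C)(C(C)C)C(C)C | intermediate (product of the key step)
12 | (2S,3S,4R)-2-[3-methoxy-4-(triisopropylsilyloxy)phenyl]-4-vinyltetrahydrofuran-3-carboxylic acid | COc1cc([C@H]2OC[C@H](C=C)[C@@H]2C(=O)O)ccc1O[Si](C(C)C)(C(C)C)C(C)C | intermediate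
13 | (2S,3S,4R)-4-formyl-2-[3-methoxy-4-(triisopropylsilyloxy)phenyl]tetrahydrofuran-3-carboxylic acid | COc1cc([C@H]2OC[C@H](C=O)[C@@H]2C(=O)O)ccc1O[Si](C(C)C)(C(C)C)C(C)C | intermediate (not isolated)
14 | (3aR,6S,6aS)-3-hydroxy-6-[3-methoxy-4-(triisopropylsilyloxy)phenyl]tetrahydro-1H,3H-furo[3,4-c]furan-1-one (C3 epimers) | COc1cc([C@H]2OC[C@H]3[C@@H]2C(=O)OC3O)ccc1O[Si](C(C)C)(C(C)C)C(C)C | intermediate
15 | 2,6-dimethoxyphenol | COc1cccc(OC)c1O | starting material
16 | (3S,3aR,6S,6aS)-3-(4-hydroxy-3,5-dimethoxyphenyl)-6-[3-methoxy-4-(triisopropylsilyloxy)phenyl]tetrahydro-1H,3H-furo[3,4-c]furan-1-one | COc1cc([C@H]2OC[C@H]3[C@@H]2C(=O)O[C@@H]3c2cc(OC)c(O)c(OC)c2)ccc1O[Si](C(C)C)(C(C)C)C(C)C | intermediate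
17 | (3S,3aR,6S,6aS)-3-(4-hydroxy-3,5-dimethoxyphenyl)-6-(4-hydroxy-3-methoxyphenyl)tetrahydro-1H,3H-furo[3,4-c]furan-1-one | COc1cc([C@H]2OC[C@H]3[C@@H]2C(=O)O[C@@H]3c2cc(OC)c(O)c(OC)c2)ccc1O | target

## Step count and least certain steps

Total: 9 steps. Longest linear sequence: 8 steps (steps 1 and 3 to 9, from vanillic acid 1); step 2 is a one-step side branch.

**Step 5 (key step).** The lithium dianion may rearrange only sluggishly, so that heating brings decomposition. The axial silyloxymethyl group of the (Z)-alkene may also let part of the material pass through a boat, which would erode the configuration at C3a.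

**Step 6.** If the primary silyl group is lost before the C6 cation forms, the freed C4 hydroxyl can lactonise onto the carboxyl group. The cation may also lose a proton or carbon dioxide and so bypass ring closure. The fallback sets out from 11 and changes the order of events. Ozonolysis as in step 7 first ties the carboxyl group up as the hydroxy lactol-lactone F1. BF3·OEt2 then closes the ether ring from the C6 cation and the silyl ether oxygen, returning to the route at 14.

**Step 8.** The acyloxycarbenium ion forms less readily than the benzylic cations at C6 and, in the product, at C3. Renewed ionisation could therefore lead to a second arylation or to opening of the ether ring, and attack through the phenol oxygen or at a ring position next to methoxy would lower regioselectivity. The fallback reverses the polarity and sets out from 14 and 15.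
- Phenol 15 is brominated para with N-bromosuccinimide to 4-bromo-2,6-dimethoxyphenol F2, silylated to the aryl bromide F3 and converted into the Grignard reagent F4.
- Excess F4 deprotonates 14, which opens to the aldehyde carboxylate, and adds to the aldehyde. Acidification relactonises to the bis-silyl lactone F5; a catalytic amount of CF3CO2H equilibrates C3 to the exo isomer through the benzylic cation.
- Removal of both silyl groups with Bu4NF/AcOH returns to the route at 17.

**Step 7.** Over-oxidation of the electron-rich arene or of the benzylic ether C–H bond by ozone would lower the yield. The fallback sets out from 12 and reaches 14 by osmium-catalysed dihydroxylation with in-situ periodate cleavage (OsO4 cat., NaIO4, 2,6-lutidine, dioxane–H2O). This reagent pair does not attack arenes and forms no new isolable compound.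

## Further compounds

F1 | step 6 | (3S,4R)-4-(tert-butyldimethylsilyloxymethyl)-5-hydroxy-3-{(R)-hydroxy[3-methoxy-4-(triisopropylsilyloxy)phenyl]methyl}dihydrofuran-2(3H)-one (C5 epimers) | COc1cc([C@H](O)[C@H]2C(=O)OC(O)[C@H]2CO[Si](C)(C)C(C)(C)C)ccc1O[Si](C(C)C)(C(C)C)C(C)C
F2 | step 8 | 4-bromo-2,6-dimethoxyphenol | COc1cc(Br)cc(OC)c1O
F3 | step 8 | (4-bromo-2,6-dimethoxyphenoxy)(tert-butyl)dimethylsilane | COc1cc(Br)cc(OC)c1O[Si](C)(C)C(C)(C)C
F4 | step 8 | [4-(tert-butyldimethylsilyloxy)-3,5-dimethoxyphenyl]magnesium bromide | COc1cc([Mg]Br)cc(OC)c1O[Si](C)(C)C(C)(C)C
F5 | step 8 | (3S,3aR,6S,6aS)-3-[4-(tert-butyldimethylsilyloxy)-3,5-dimethoxyphenyl]-6-[3-methoxy-4-(triisopropylsilyloxy)phenyl]tetrahydro-1H,3H-furo[3,4-c]furan-1-one | COc1cc([C@H]2OC[C@H]3[C@@H]2C(=O)O[C@@H]3c2cc(OC)c(O[Si](C)(C)C(C)(C)C)c(OC)c2)ccc1O[Si](C(C)C)(C(C)C)C(C)C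
F0 | step 7 | none | none
A1 | alternative 1 | (2S,3E)-2-[(S)-(4-benzyloxy-3-methoxyphenyl)(hydroxy)methyl]-4-(4-benzyloxy-3,5-dimethoxyphenyl)but-3-enoic acid | COc1cc([C@@H](O)[C@@H](C(=O)O)/C=C/c2cc(OC)c(OCc3ccccc3)c(OC)c2)ccc1OCc1ccccc1
A2 | alternative 1 | formaldehyde | C=O
A3 | alternative 1 | di-O-benzyl ether of the target | COc1cc([C@H]2OC[C@H]3[C@@H]2C(=O)O[C@@H]3c2cc(OC)c(OCc3ccccc3)c(OC)c2)ccc1OCc1ccccc1
A4 | alternative 2 | 2-vinyloxirane (butadiene monoxide) | C=CC1CO1
A5 | alternative 2 | dibenzyl 2-(4-benzyloxy-3-methoxybenzylidene)malonate | COc1cc(C=C(C(=O)OCc2ccccc2)C(=O)OCc2ccccc2)ccc1OCc1ccccc1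
A6 | alternative 2 | dibenzyl 2-(4-benzyloxy-3-methoxyphenyl)-4-vinyltetrahydrofuran-3,3-dicarboxylate (2,4-trans) | COc1cc([C@H]2OC[C@H](C=C)C2(C(=O)OCc3ccccc3)C(=O)OCc3ccccc3)ccc1OCc1ccccc1
A7 | alternative 3 | 4-benzyloxy-3-methoxybenzaldehyde (O-benzylvanillin) | COc1cc(C=O)ccc1OCc1ccccc1
A8 | alternative 3 | methyl 3-(acetoxymethyl)-2-(trimethylsilyl)but-3-enoate | COC(=O)C([Si](C)(C)C)C(=C)COC(C)=O
A9 | alternative 3 | methyl 2-(4-benzyloxy-3-methoxyphenyl)-4-methylenetetrahydrofuran-3-carboxylate (2,3-trans) | COc1cc([C@H]2OCC(=C)[C@@H]2C(=O)OC)ccc1OCc1ccccc1
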